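The earlier runs and the new flask were generated by integration from invented constants.

A small charge of substrate, smaller than Saturday's and Thursday's, raises one question for this flask: does a steady pace have time to work through it by 6.0 min? We reckon this in fractions of this flask's charge.

| setting | Saturday's | Thursday's | Tuesday's | flask |
|---|---|---|---|---|
| substrate | 0.28 M (fed, over 2.0 min) | 0.44 M (fed, over 2.0 min) | 0.20 M (fed, over 2.0 min) | 0.20 M (fed, over 2.0 min) |
| gas | 45 mM (held) | 45 mM (held) | 45 mM (held) | 45 mM (held) |
| free catalyst | 0.40 mM | 0.40 mM | 0.60 mM | 0.40 mM |
| remark | run made earlier | run made earlier | run made earlier |  |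
| time |  |  |  | 6.0 min |

| run | time / min | product / % | substrate / % |
|---|---|---|---|
| Saturday's | 0.250 | 1.5 | 11.5 |
| Saturday's | 0.667 | 6.2 | 26.6 |
| Saturday's | 1.33 | 15.3 | 51.3 |
| Saturday's | 2.00 | 25.3 | 76.2 |
| Saturday's | 3.00 | 39.1 | 60.8 |
| Saturday's | 4.00 | 53.2 | 46.7 |
| Thursday's | 0.250 | 1.5 | 11.3 |
| Thursday's | 0.667 | 4.4 | 29.4 |
| Thursday's | 1.33 | 9.3 | 56.3 |
| Thursday's | 2.00 | 16.0 | 83.4 |
| Thursday's | 3.00 | 25.2 | 73.9 |
| Thursday's | 4.00 | 35.5 | 63.7 |
| Tuesday's | 0.333 | 4.1 | 12.1 |
| Tuesday's | 0.833 | 14.8 | 26.0 |
| Tuesday's | 1.50 | 31.3 | 42.8 |
| Tuesday's | 2.50 | 58.5 | 40.9 |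
| Tuesday's | 4.00 | 91.9 | 6.4 |

(readings scatter by 0.5 percentage points)

- at the start none of the gas is in solution
- percentages count the whole charge, also what has not yet gone in

* the product in the flask at 6.0 min, as a percentage of the substrate charged
* the substrate in the flask at 6.0 min, as a percentage of the substrate charged
* concentration of released group at 6.0 min, in M

Saturday's and Thursday's runs have this flask's catalyst and gas, so we read the flask from them. At the end of the feed, Thursday's product counts as 0.352 of this charge and Saturday's as 0.354. We take that for this flask. Thursday's product then gives the pace: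

pace = product gained after the feed / time / this charge = 0.214 /min

end of feed + (whole charge − made) / pace = 5.02 min

This is the clearing time, the moment a held pace brings product to the whole charge. Saturday's pace, 0.195 /min, is slower and gives 5.32 min. Both come before the reading.

The second way uses Tuesday's run, with the same charge and more catalyst. If pace followed catalyst, this flask's 6.0 min would match Tuesday's 4.00 min, where 6.4 % substrate stood. The two ways part, and the test is Tuesday's own pace:

Tuesday's pace from 1.50 min to 2.50 min = 0.272 /min, which is 1.27 times Thursday's, against a catalyst ratio of 1.50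

So on these readings the catalyst clock runs fast, though Tuesday's charge also differs from Thursday's. Tuesday's last reading corresponds to about 5.07 min here, still before 6.0 min. Yet that reading still shows substrate, so we expect a tail past the clearing time in this flask. We expect less substrate than 6.4 %, but not zero.

The forecast, reading “saturation kinetics, first order in catalyst”, which differs from our stretch, gave 93.5 % product (87 % to 98 %), 5.5 % substrate (1.5 % to 12 %) and 0.187 M released group (0.172 M to 0.198 M).

The flask gives 97.6 % product, 2.42 % substrate and 0.195 M released group, inside the forecast's ranges.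

    substrate + catalyst intermediate A ⇌ catalyst intermediate B (K = 258 /M, k = 125 /M/s)
    gas ⇌ reagent, rate k2*(csat - [reagent]) (kL = 0.0605 /s)
    catalyst intermediate C → released group + catalyst intermediate D (k = 12.5 /s)
    catalyst intermediate D → free catalyst + product (k = 16.7 /s)
    catalyst intermediate B → catalyst intermediate C (k = 104 /s)
    reagent + free catalyst → catalyst intermediate A (k = 73.6 /M/s)

The resting state moves: free catalyst is 62.8 % of the catalyst charged at 3.00 min, while at 6.00 min catalyst intermediate A holds 77.2 %. Our clearing time lies 0.980 min before the reading, and this flask still holds 2.42 % substrate. Read at 2.5 min, the same flask is short of the clearing time, so pace times time to go gives 53.9 % substrate left. It holds 57.2 %.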